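0.563 of E for each unit of Q lost: the larch run shows this at its last reading, and E found over Q lost is the E share, an apparent selectivity. You are about to repeat these flasks, so here they are, with the readings and the questions.

| flask | Q | G | temperature | remark | time |
|---|---|---|---|---|---|
| alder | 0.025 M | 2 equiv | −8 °C | run made earlier |  |
| larch | 0.10 M | 2 equiv | 20 °C | run made earlier |  |
| maple | 0.050 M | 3 equiv | −8 °C | run made earlier |  |
| Sunday's | 0.050 M | 2.00 equiv |  | at −20 °C until 6.0 min, from then on at 30 °C | 30 min |
| Tuesday's | 0.050 M | 2.00 equiv | −20 °C |  | 30 min |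
| Saturday's | 0.050 M | 2.00 equiv | 30 °C |  | 30 min |
| Wednesday's | 0.050 M | 2.00 equiv | 5 °C |  | 30 min |

- alder (time / min: E / %, Q / %): 3.00: 2.7, 96.2; 6.00: 3.8, 92.7; 8.00: 6.8, 92.4; 12.0: 7.6, 90.4
- larch (time / min: E / %, Q / %): 0.200: 5.9, 91.0; 0.417: 8.5, 84.8; 1.00: 17.9, 70.1; 3.00: 29.1, 48.3
- maple (time / min: E / %, Q / %): 1.33: 2.9, 96.7; 3.00: 7.3, 90.3; 6.00: 12.3, 83.4; 12.0: 19.0, 69.5

(each reading ± 1 percentage point)

- a reading or a percentage of E counts all its forms, free or not
- a reading of Q is of its free form alone

- the flask with the highest amount of E, in percent of the Q charged ("all alike" if they lie within 1.5 percentage points) (Sunday's / Tuesday's / Saturday's / Wednesday's / all alike)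
- final E, as a percentage of the Q charged, in Sunday's
- final E, as a percentage of the Q charged, in Tuesday's
- final E, as a percentage of the Q charged, in Saturday's
- final E, as a percentage of the Q charged, in Wednesday's

Read the last row of each table, E against Q. The alder run gives 0.792, though on a loss of 9.6 percentage points, so a scatter of 1 point per reading moves it visibly. The maple run gives 0.623, and the larch run, at 20 °C, gives 0.563, lower than either. Now go up the larch table: its first row reads 0.656 and its third 0.599, so within that run the share stays put inside the scatter.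

That gives you a gauge. Read the Q lost and multiply by 0.563, and you have the E to expect while the share holds. An E below that product says the share has moved or E is being used up. But the larch readings stop at 3.00 min and the cold ones at 12.0 min, while the questions run to 30 min.

The forecast names Wednesday's as richest, with 40 % there, 19.5 % in Sunday's, 13.5 % in Tuesday's and 17.5 % in Saturday's, on the reading that “The side loss is steady”.

The flasks give 13.1 % in Sunday's, 13.2 % in Tuesday's, 12.0 % in Saturday's and 22.6 % in Wednesday's, so Wednesday's leads.

    Q + G ⇌ E (K = 7.10 M⁻¹, k = 0.00820 M⁻¹ s⁻¹, Ea = 49.0 kJ mol⁻¹, ΔH = 2.00 kJ mol⁻¹)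
    Q + G ⇌ Z (K = 31.0 M⁻¹, k = 0.00340 M⁻¹ s⁻¹, Ea = 51.0 kJ mol⁻¹, ΔH = −35.0 kJ mol⁻¹)
    D ⇌ E, rate k3*(cs3 - [E]) while solid is left; crystals form when [E] > cs3 (solubility = 33.0 mM, k = 0.00470 s⁻¹)
    G + E → L (k = 0.00210 M⁻¹ s⁻¹, Ea = 62.0 kJ mol⁻¹)
    (constants at 5 °C)

Saturday's ends with 35 % of its Q free, so the gauge expects 36.6 % of E, yet it holds 12.0 %, a share of 0.185. At 1.62 min Saturday's makes dissolved E 3.33 times as fast as it uses it up, each step taken net, but at 30.0 min that ratio is 0.743, below one, with L at 35.2 %. Take a neighbour like Saturday's with 5.00 equiv of G: it ends with 5.3 % of Q free, so the gauge expects 53.3 %. The computed E there is 4.68 %, with L at 79.0 %.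

The readings come from a simulation for an exercise, and the scatter is random.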